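**Two stalls.** Monday's run stalls with 68.6% of its substrate left, more than Thursday's 57.2%, although Monday's charge of reagent is larger. More reagent thus goes with less conversion, which points to the step from reagent and free catalyst to spent catalyst.

| setting | Thursday's | Monday's | teal | violet | grey | blue |
|---|---|---|---|---|---|---|
| substrate | 0.20 M | 0.20 M | 0.20 M | 0.20 M | 0.20 M (fed, over 80 s) | 0.20 M |
| reagent | 0.26 M | 0.39 M | 0.260 M (fed, over 80 s) | 0.260 M (in portions, 2, over 80 s) | 0.260 M | 0.260 M |
| free catalyst | 5 mM | 5 mM | 5.0 mM | 5.0 mM | 5.0 mM | 5.0 mM |
| remark | run made earlier | run made earlier | all else is in the flask from the start; the feed brings no volume worth counting | first portion at the start, last at 80 s | all else is in the flask from the start; the feed brings no volume worth counting | everything together at the start |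
| time |  |  | 2.0 min | 2.0 min | 2.0 min | 2.0 min |

| run | time / s | side product / % | target / % | substrate / % |
|---|---|---|---|---|
| Thursday's | 10.0 | 26.3 | 2.2 | 70.5 |
| Thursday's | 15.0 | 31.8 | 1.9 | 64.4 |
| Thursday's | 25.0 | 37.1 | 1.3 | 61.0 |
| Thursday's | 40.0 | 39.6 | 2.6 | 58.9 |
| Thursday's | 60.0 | 40.5 | 2.0 | 56.5 |
| Thursday's | 80.0 | 41.9 | 2.3 | 57.2 |
| Monday's | 10.0 | 22.3 | 1.6 | 74.3 |
| Monday's | 12.0 | 24.0 | 2.4 | 72.5 |
| Monday's | 20.0 | 28.0 | 1.7 | 69.7 |
| Monday's | 25.0 | 28.2 | 2.1 | 69.4 |
| Monday's | 30.0 | 30.0 | 1.6 | 68.5 |
| Monday's | 40.0 | 29.2 | 2.3 | 68.6 |

(readings scatter by 0.5 percentage points)

- in percentages every species weighs as the substrate in it: one side product counts as two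
- for target the idle complex is counted in
- the analysis behind the earlier runs scatters by 0.5 percentage points, standard deviation
- steps that have been proposed: substrate + free catalyst -> free catalyst + open intermediate; free catalyst + open intermediate <-> catalyst intermediate; reagent + catalyst intermediate -> free catalyst + target; reagent + free catalyst -> spent catalyst; free catalyst + target <-> idle complex; substrate + open intermediate -> side product

1. the flask that comes out highest in amount of side product, in percent of the substrate charged, or "all alike" when all lie within 1.5 percentage points (teal / violet / grey / blue / all alike)
2. side product at the end, in percent of the substrate charged, teal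
3. side product at the end, in percent of the substrate charged, violet
4. side product at the end, in percent of the substrate charged, grey
5. side product at the end, in percent of the substrate charged, blue

**Fastest rung.** Open intermediate holds hardly any of the charge: in Thursday's run at 10.0 s, substrate, target and side product nearly close the balance. It can therefore be reckoned as steady, and each opening that ends in side product costs two substrates.

**Middle rung.** Thursday's target and the whole catalyst charge together account for 3.69% of the reagent, so reagent stands nearly constant and catalyst death is pseudo-first-order. Thursday's approach to the stall reads as a catalyst life of 10.2 s. If that step ends the catalyst, then at a fixed catalyst charge life varies inversely with reagent, and so does the total logarithmic fall of substrate. Thursday's last reading gives 0.145 M and Monday's 0.147 M for the catalyst budget at 5 mM of free catalyst, the standing reagent times the natural logarithm of substrate charged over substrate left.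

**Slowest rung.** The feeds last longer than a catalyst life, so the recipe sets the reagent that catalyst meets. Blue carries Thursday's charges, so this reckoning merely returns Thursday's 57.2% substrate left for blue. Violet's first portion, reckoned as standing alone, leaves 32.7%. Teal's ramp is reckoned to use up one life's exposure in 40.3 s, at a mean reagent of 0.0656 M, which leaves 11.0%, less than violet's figure. In grey, 12.7% of the substrate has arrived after one reckoned life, so this reckoning expects low side product.

**The forecast.** Holding that “Loss is therefore set by the catalyst's time integral”, the forecast names teal and gives 75% for teal, 62% for violet, 6% for grey and 41.5% for blue. Its teal keeps 15% substrate, where the reckoning here keeps 11.0%.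

**The result.** Teal comes out highest at 81.9%, above the forecast's 75%, with violet at 64.0%, grey at 2.97% and blue at 41.0%. substrate + free catalyst → free catalyst + open intermediate (k = 11.4 /M/s); free catalyst + open intermediate ⇌ catalyst intermediate (K = 39.0 /M, k = 44.4 /M/s); reagent + catalyst intermediate → free catalyst + target (k = 19.8 /M/s); reagent + free catalyst → spent catalyst (k = 0.772 /M/s); free catalyst + target ⇌ idle complex, settled at all times (K = 350 /M); substrate + open intermediate → side product (k = 2.48 /M/s)

Teal ends with 12.4% substrate and 5.53% target. Through the budget, teal behaves like a flask standing at 0.0695 M of reagent. The budget holds no substrate charge, and the neighbour like teal but charged with 0.080 M of substrate ends with 11.8% substrate.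

The numbers in the tables stem from a simulated flask for substances that don't exist; scatter was added.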